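**Strategy**

The lactone carboxyl of the isochromanone ring (C1 with its carbonyl oxygen and ring oxygen O2) is treated as a molecule of CO2 inserted between the arene carbon C8a and the carbinol carbon C3. The key step is a copper-catalysed carboxylation of an aryl iodide at C8a with CO2; the carboxylate so formed displaces a C3 mesylate in the same flask (6-exo-tet, inversion), closing the ring and setting C3. It exploits that C8a lies ortho to the C8 oxygen and para to the C6 oxygen, so iodine enters there selectively. The precursor is an erythro (1S,2R) acetate mesylate made from D-lactate; geranylation of the unchelated C6 phenol comes last.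

Key step: step 9

Remark: isochroman-1-one numbering is used throughout (C1 lactone carbonyl, O2 ring oxygen, C3 methyl-bearing carbon, C4 acetoxy-bearing carbon, C4a–C8a arene); with this numbering the target is the cis-(3S,4S) isomer.

**Route**

Step 1
Reactants: 1 3-bromo-4,5-dihydroxybenzaldehyde
Product: 2 3-bromo-5-hydroxy-4-methoxybenzaldehyde
Conditions: MeI (1.05 equiv), Li2CO3, DMF, 40 °C
Reagents that add atoms: iodomethane CI
Why: The 4-OH para to the formyl group is the more acidic phenol, so the weak base should form only its phenoxide, which is methylated (regioselective Williamson ether synthesis).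

Step 2
Reactants: 2 3-bromo-5-hydroxy-4-methoxybenzaldehyde
Product: 4 5-bromo-4-methoxybenzene-1,3-diol, via aryl formate 3 (not isolated)
Conditions: mCPBA (1.3 equiv), CH2Cl2, 0 °C → rt; then K2CO3 (cat.), MeOH, rt
Reagents that add atoms: mCPBA O=C(OO)c1cccc(Cl)c1
Why: Baeyer–Villiger (Dakin-type) oxidation of the electron-rich benzaldehyde, with aryl migration promoted by the para-methoxy group, should give the aryl formate, which methanolysis cleaves to the phenol.

Step 3
Reactants: 4 5-bromo-4-methoxybenzene-1,3-diol
Product: 5 1-bromo-2-methoxy-3,5-bis(methoxymethoxy)benzene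
Conditions: MOMCl (2.5 equiv), iPr2NEt, CH2Cl2, 0 °C → rt
Reagents that add atoms: chloromethyl methyl ether COCCl
Why: O-Alkylation of both phenols gives MOM acetals, a protecting group that tolerates the organolithium step and the later Lewis-acidic zinc reagents.

Step 4
Reactants: 6 methyl (R)-lactate
Product: 7 (R)-2-hydroxy-N-methoxy-N-methylpropanamide
Conditions: MeNH(OMe)·HCl, iPrMgCl, THF, −20 → 0 °C
Reagents that add atoms: N,O-dimethylhydroxylamine hydrochloride CNOC.Cl
Why: Aminolysis of the ester by the chloromagnesium amide of N,O-dimethylhydroxylamine (Weinreb amide formation) should proceed without touching the stereocentre.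

Step 5
Reactants: 5 1-bromo-2-methoxy-3,5-bis(methoxymethoxy)benzene and 7 (R)-2-hydroxy-N-methoxy-N-methylpropanamide
Product: 9 (2R)-2-hydroxy-1-[2-methoxy-3,5-bis(methoxymethoxy)phenyl]propan-1-one, via aryllithium 8 (not isolated)
Conditions: 5, n-BuLi, THF, −78 °C; then 7 (pre-treated with iPrMgCl, THF, −20 °C), −78 → 0 °C; aq. NH4Cl
Reagents that add atoms: none
Why: Bromine–lithium exchange followed by Weinreb ketone synthesis, in which the chelated tetrahedral intermediate prevents over-addition and the α-alkoxide prevents enolisation and so racemisation.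

Step 6
Reactants: 9 (2R)-2-hydroxy-1-[2-methoxy-3,5-bis(methoxymethoxy)phenyl]propan-1-one
Product: 10 (1S,2R)-1-[2-methoxy-3,5-bis(methoxymethoxy)phenyl]propane-1,2-diol
Conditions: Zn(BH4)2, Et2O, −30 → 0 °C
Reagents that add atoms: none
Why: Chelation-controlled (Cram-chelate) reduction, in which zinc binds the carbonyl and α-hydroxy oxygens and hydride attacks anti to the methyl group, should give the anti (erythro) diol and so set the benzylic carbon as S.

Step 7
Reactants: 10 (1S,2R)-1-[2-methoxy-3,5-bis(methoxymethoxy)phenyl]propane-1,2-diol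
Product: 11 (1S,2R)-1-[2-iodo-6-methoxy-3,5-bis(methoxymethoxy)phenyl]propane-1,2-diol
Conditions: NIS (1.05 equiv), MeCN, 0 °C, dark
Reagents that add atoms: N-iodosuccinimide O=C1CCC(=O)N1I
Why: Electrophilic aromatic iodination should occur ortho to one MOM ether and para to the other (the position next to the side chain), as is general for 3,5-dialkoxyalkylbenzenes, while the site between the two ethers is shielded.

Step 8
Reactants: 11 (1S,2R)-1-[2-iodo-6-methoxy-3,5-bis(methoxymethoxy)phenyl]propane-1,2-diol
Product: 13 (1S,2R)-1-[2-iodo-6-methoxy-3,5-bis(methoxymethoxy)phenyl]-2-(methanesulfonyloxy)propyl acetate, via hydroxy mesylate 12 (not isolated)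
Conditions: MsCl (1.05 equiv), pyridine, CH2Cl2, −20 → 0 °C; then Ac2O, DMAP (cat.), rt
Reagents that add atoms: methanesulfonyl chloride CS(=O)(=O)Cl; acetic anhydride CC(=O)OC(C)=O
Why: Site-selective sulfonylation of the less hindered non-benzylic hydroxyl (the benzylic one is flanked by the iodo and methoxy ortho substituents), followed by DMAP-catalysed acetylation of the remaining hydroxyl, both with retention.

Step 9
Reactants: 13 (1S,2R)-1-[2-iodo-6-methoxy-3,5-bis(methoxymethoxy)phenyl]-2-(methanesulfonyloxy)propyl acetate
Product: 15 (3S,4S)-5-methoxy-6,8-bis(methoxymethoxy)-3-methyl-1-oxoisochroman-4-yl acetate, via zinc carboxylate 14 (not isolated)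
Conditions: CO2 (1 atm), CuI (10 mol %), TMEDA (20 mol %), Et2Zn (3 equiv), DMSO, 40 °C; then 75 °C, same flask
Reagents that add atoms: carbon dioxide O=C=O
Why: Copper-mediated iodine–metal exchange with Et2Zn should give an arylzinc/arylcopper species that inserts CO2 to the zinc carboxylate 14 (copper-catalysed carboxylation of aryl iodides with CO2), and on warming in DMSO the carboxylate oxygen should displace the C3 mesylate (carboxylate O-alkylation, as in δ-lactone formation from sulfonyloxy acids). The six-membered lactone ring closes in the 6-exo-tet mode, with the leaving group outside the new ring. C3 is set by stereospecific SN2 inversion of the (R)-mesylate to (S), which places the methyl group cis to the C4 acetate, whose (S) configuration is untouched. The step needs chemoselectivity for the C–I bond over acetate and mesylate, which the mild arylzinc/arylcopper nucleophile secures where an aryllithium or Grignard reagent would attack the neighbouring acetate. It also needs closure at C3 and not at benzylic C4, secured because C4 carries an acetate that is no leaving group, and direct displacement must outrun acetoxonium participation, which the anionic nucleophile in a dipolar aprotic solvent favours.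

Step 10
Reactants: 15 (3S,4S)-5-methoxy-6,8-bis(methoxymethoxy)-3-methyl-1-oxoisochroman-4-yl acetate
Product: 16 (3S,4S)-6,8-dihydroxy-5-methoxy-3-methyl-1-oxoisochroman-4-yl acetate
Conditions: ZnBr2, n-PrSH, CH2Cl2, 0 °C → rt
Reagents that add atoms: none
Why: Lewis acid–thiol cleavage of the two MOM acetals, in which the thiol traps the methoxymethyl cation, should leave the acetate, the lactone and the electron-rich ring untouched.

Step 11
Reactants: 16 (3S,4S)-6,8-dihydroxy-5-methoxy-3-methyl-1-oxoisochroman-4-yl acetate and 17 geranyl bromide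
Product: 18 (3S,4S)-6-[(2E)-3,7-dimethylocta-2,6-dienyloxy]-8-hydroxy-5-methoxy-3-methyl-1-oxoisochroman-4-yl acetate (target)
Conditions: K2CO3 (1.2 equiv), acetone, rt
Reagents that add atoms: none
Why: Williamson etherification should take place at the more acidic, non-chelated C6 phenol (para to the lactone carbonyl), because the C8 phenol is held in a hydrogen bond to that carbonyl.

**Compound list**

1 | 3-bromo-4,5-dihydroxybenzaldehyde | O=Cc1cc(O)c(O)c(Br)c1 | starting material
2 | 3-bromo-5-hydroxy-4-methoxybenzaldehyde | COc1c(O)cc(C=O)cc1Br | intermediate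
3 | 3-bromo-5-hydroxy-4-methoxyphenyl formate (not isolated) | COc1c(O)cc(OC=O)cc1Br | intermediate
4 | 5-bromo-4-methoxybenzene-1,3-diol | COc1c(O)cc(O)cc1Br | intermediate
5 | 1-bromo-2-methoxy-3,5-bis(methoxymethoxy)benzene | COc1c(OCOC)cc(OCOC)cc1Br | intermediate
6 | methyl (R)-lactate | COC(=O)[C@@H](C)O | starting material
7 | (R)-2-hydroxy-N-methoxy-N-methylpropanamide | CON(C)C(=O)[C@@H](C)O | intermediate
8 | [2-methoxy-3,5-bis(methoxymethoxy)phenyl]lithium (not isolated) | COc1c(OCOC)cc(OCOC)cc1[Li] | intermediate
9 | (2R)-2-hydroxy-1-[2-methoxy-3,5-bis(methoxymethoxy)phenyl]propan-1-one | COc1c(OCOC)cc(OCOC)cc1C(=O)[C@@H](C)O | intermediate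
10 | (1S,2R)-1-[2-methoxy-3,5-bis(methoxymethoxy)phenyl]propane-1,2-diol | COc1c(OCOC)cc(OCOC)cc1[C@H](O)[C@@H](C)O | intermediate
11 | (1S,2R)-1-[2-iodo-6-methoxy-3,5-bis(methoxymethoxy)phenyl]propane-1,2-diol | COc1c(OCOC)cc(OCOC)c(I)c1[C@H](O)[C@@H](C)O | intermediate
12 | (1S,2R)-1-hydroxy-1-[2-iodo-6-methoxy-3,5-bis(methoxymethoxy)phenyl]propan-2-yl methanesulfonate (not isolated) | COc1c(OCOC)cc(OCOC)c(I)c1[C@H](O)[C@@H](C)OS(C)(=O)=O | intermediate
13 | (1S,2R)-1-[2-iodo-6-methoxy-3,5-bis(methoxymethoxy)phenyl]-2-(methanesulfonyloxy)propyl acetate | COc1c(OCOC)cc(OCOC)c(I)c1[C@H](OC(C)=O)[C@@H](C)OS(C)(=O)=O | intermediate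
14 | 2-[(1S,2R)-1-acetoxy-2-(methanesulfonyloxy)propyl]-3-methoxy-4,6-bis(methoxymethoxy)benzoic acid, formed as its zinc carboxylate and drawn as the acid (not isolated) | COc1c(OCOC)cc(OCOC)c(C(=O)O)c1[C@H](OC(C)=O)[C@@H](C)OS(C)(=O)=O | intermediate
15 | (3S,4S)-5-methoxy-6,8-bis(methoxymethoxy)-3-methyl-1-oxoisochroman-4-yl acetate | COc1c(OCOC)cc(OCOC)c2c1[C@H](OC(C)=O)[C@H](C)OC2=O | intermediate
16 | (3S,4S)-6,8-dihydroxy-5-methoxy-3-methyl-1-oxoisochroman-4-yl acetate | COc1c(O)cc(O)c2c1[C@H](OC(C)=O)[C@H](C)OC2=O | intermediate
17 | geranyl bromide, (2E)-1-bromo-3,7-dimethylocta-2,6-diene | BrC/C=C(\C)CCC=C(C)C | starting material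
18 | (3S,4S)-6-[(2E)-3,7-dimethylocta-2,6-dienyloxy]-8-hydroxy-5-methoxy-3-methyl-1-oxoisochroman-4-yl acetate | COc1c(OC/C=C(\C)CCC=C(C)C)cc(O)c2c1[C@H](OC(C)=O)[C@H](C)OC2=O | target

**Step count and risks**

Total step count: 11. Longest linear sequence: 10 steps (1 → 18 through steps 1–3 and 5–11; step 4 is a one-step side branch).

Steps most likely to fail:

Step 9 (key step). Iodine–metal exchange or CO2 insertion at the doubly ortho-substituted C8a may be sluggish, so that protodeiodination on work-up dominates. The zinc carboxylate may also close too slowly, which would let acetate participation at C3 compete. Fallback, setting out from 13 and coming back at 15: palladium-catalysed alkoxycarbonylation of 13 (Pd(OAc)2, Xantphos, CO 1 atm, 2-(trimethylsilyl)ethanol, Et3N, DMF, 80 °C) should give 2-(trimethylsilyl)ethyl 2-[(1S,2R)-1-acetoxy-2-(methanesulfonyloxy)propyl]-3-methoxy-4,6-bis(methoxymethoxy)benzoate F1. TBAF in THF (0 → 40 °C) then fragments the silylethyl ester to the free carboxylate 14 (here as its ammonium salt), which displaces the C3 mesylate with inversion to give 15. The carbonyl carbon then comes from CO, and the two bonds are made in separate operations.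

Step 8. Site selectivity in the sulfonylation may be lost (bis-mesylation or reaction at the benzylic hydroxyl), the hydroxy mesylate may close to the epoxide under the basic conditions, or acylation of the hindered benzylic hydroxyl may stay incomplete. Fallback, setting out from 11 and coming back at 13: exhaustive acetylation (Ac2O, DMAP, pyridine, 40 °C) should give (1S,2R)-1-[2-iodo-6-methoxy-3,5-bis(methoxymethoxy)phenyl]propane-1,2-diyl diacetate F2. Lipase hydrolysis (Candida antarctica lipase B, phosphate buffer pH 7/MTBE, 30 °C) should remove only the accessible non-benzylic acetate, under neutral conditions that suppress acyl migration, to give (1S,2R)-2-hydroxy-1-[2-iodo-6-methoxy-3,5-bis(methoxymethoxy)phenyl]propyl acetate F3. Mesylation (MsCl, Et3N, CH2Cl2, −20 °C) then gives 13.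

Step 6. Facial selectivity may be poor if the ortho-methoxy group competes for zinc, so that the Cram chelate is not the reacting species. Fallback, setting out from 9 and coming back at 10: catalyst-controlled Noyori asymmetric transfer hydrogenation (RuCl[(R,R)-TsDPEN](p-cymene), HCO2H/Et3N 5:2, rt), in which the hydride face is chosen by the catalyst according to the aryl ketone model and not by the substrate chelate. This fallback makes no compound outside the list (F0).

Further compounds
F1 | step 9 | 2-(trimethylsilyl)ethyl 2-[(1S,2R)-1-acetoxy-2-(methanesulfonyloxy)propyl]-3-methoxy-4,6-bis(methoxymethoxy)benzoate | COc1c(OCOC)cc(OCOC)c(C(=O)OCC[Si](C)(C)C)c1[C@H](OC(C)=O)[C@@H](C)OS(C)(=O)=O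
F2 | step 8 | (1S,2R)-1-[2-iodo-6-methoxy-3,5-bis(methoxymethoxy)phenyl]propane-1,2-diyl diacetate | COc1c(OCOC)cc(OCOC)c(I)c1[C@H](OC(C)=O)[C@@H](C)OC(C)=O
F3 | step 8 | (1S,2R)-2-hydroxy-1-[2-iodo-6-methoxy-3,5-bis(methoxymethoxy)phenyl]propyl acetate | COc1c(OCOC)cc(OCOC)c(I)c1[C@H](OC(C)=O)[C@@H](C)O
F0 | step 6 | none | none
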